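The constants belong to no real substance; the run is a simulation.

The isomer of the product is what a small charge has to yield, so I wanted to know how much of it each flask held at the end.

    substrate + coupling partner ⇌ adduct (K1 = 490 /M, k1 = 7000 /M/s)
    adduct ⇌ target (K2 = 4.8, k2 = 1.2 /s)
    target ⇌ isomer of the product (K3 = 12, k3 = 0.023 /s)

| flask | substrate | coupling partner | time | remark |
|---|---|---|---|---|
| elm | 0.0010 M | 1.05 mM | 2.0 min | everything together at the start |
| larch | 0.0010 M | 1.05 mM (fed, over 80 s) | 2.0 min | all else is in the flask from the start; the feed brings no volume worth counting |
| maple | 0.0010 M (fed, over 80 s) | 1.05 mM | 2.0 min | all else is in the flask from the start; the feed brings no volume worth counting |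

- the flask that comes out highest in amount of isomer of the product, in percent of the substrate charged, or "all alike" when all lie within 1.5 percentage points (elm / larch / maple / all alike)
- isomer of the product at the end, in percent of the substrate charged, elm
- isomer of the product at the end, in percent of the substrate charged, larch
- isomer of the product at the end, in percent of the substrate charged, maple

1. In elm the first step starts with a forward half-life of 0.0943 s, and the second relaxes with a half-life of 0.478 s. The third relaxes in 27.8 s, far slower, so I took it as the rate-limiting step, with substrate, adduct and target in equilibrium among themselves.

2. On that rung, adduct over substrate is the first constant times c(coupling partner), and target over adduct is the second constant. So the target's share of the material not yet isomer depends on c(coupling partner). After the fast steps in elm I reckoned c(coupling partner) at 0.475 mM, which gave a share of 47.6%.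

3. As isomer forms in elm, c(coupling partner) falls. At full equilibrium I reckoned 0.193 mM, with a share of 29.3%. I replaced the falling curve of the share by the mean of these two values, 38.4%.

4. With that mean share, my reckoning has the isomer rise exponentially towards a ceiling of 82.2%. Its rate is the mean drain constant, the third forward constant times the sum of the mean share and the reciprocal of the third equilibrium constant: 0.645 /min. For elm this gave 59.6%. Using the end shares instead gave 66.9% and 50.3%, and I took that spread as the error of replacing the curve by its mean.

5. The feeds last 80 s, longer than the third relaxation. Fed material arrives on average 40.0 s late, so I read larch and maple as elm at 80.0 s: 47.4% and 47.4%. My choice was elm.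

The forecast said elm, with 61% for elm, 51% for larch and 50.7% for maple, holding that “larch and maple nearly match because the two reagents are almost equimolar”. My figures for larch and maple lay below the forecast's.

Elm came out highest at 60.6%, against 50.3% for larch and 50.0% for maple, as the forecast said. Elm read at 80 s stood at 49.9%, level with both. With the mean drain constant, the delay cost 12 percentage points, and elm and larch differed by 10 points.

For elm read at 30 s, the mean drain constant gave 22.7%. The computed value was 24.8%.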